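## Analysis of the target

The target (CNP0255890.0) is a linear decamer of benzene rings joined only by nine diaryl ether oxygens, carrying 26 free phenolic hydroxyls and no ring-to-ring carbon–carbon bond. With the rings lettered A to J from the 2,4,6-trihydroxyphenyl end, ring A is ether-linked through C1. Rings B, D, F and H are 3,5-dihydroxy-1,4-phenylene units, with a crowded ether oxygen on C4 between two hydroxyls and an open one on C1. Rings C, E, G and I are 3,4,5-trihydroxy-1,2-phenylene units, and ring J is a terminal 3,4,5-trihydroxyphenyl group. There is no stereocenter and the diaryl ether axes rotate freely, so the problem is one of regiochemistry and of making many similar bonds in a fixed order. The free polyphenol oxidises readily in air, above all under base, so all hydroxyls of rings B to J are carried as methyl ethers until the last step. The difficulty lies in the ether bonds: every one of the nine has at least one carbon flanked by two oxygen substituents, and all partners are electron-rich. The strategy rests on ring A: its ether carbon C1 lies between the hydroxyl carbons C2 and C6, with the third hydroxyl on C4, which is the enol form of a 2-aryloxycyclohexane-1,3,5-trione. Ring A can therefore be folded from acyclic 1,3-dicarbonyl pieces in which the ether oxygen already sits on an sp3 carbon.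

## Retrosynthetic reasoning

**28 to 27.** The 23 hydroxyls of rings B to J in 28 are traced back to methyl ethers in 27. Methyl ethers survive organolithium chemistry, copper couplings at 110 °C, peracid and hot alkali, and a boron Lewis acid removes them at the end without touching the diaryl ether bonds, whose carbons are closed to SN2 attack.

**27 to 25.** The two C–H bonds at C3 and C5 of ring A are traced back to C–CO2Me in 25. The esters are the activating groups of the ring synthesis. Forward, saponification gives carboxyl groups flanked by two ring hydroxyls, which lose CO2 easily through ipso protonation of the electron-rich ring.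

**25 to 22 and 23.** The bonds C2–C3 and C5–C6 of ring A are cut. This removes ring A entirely and leaves its ether oxygen on the sp3 carbon of 22, so no substitution at the crowded aryl carbon C1 of ring A is ever needed. The oxygens on C2 and C6 come from the two ester carbonyls of 22 and the oxygen on C4 from the ketone of 23. Forward, both methylene carbons of 23 must acylate the two esters of 22 through carbon, and the triketone must enolise to the arene.

**22 to 20 and 21.** The O–C(sp3) bond is cut. Forward, the unhindered phenoxide of 20 (its hydroxyl on C1 of ring B has two ortho hydrogens) displaces chloride from 21.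

**20 to 18.** The hydroxyl on C1 of ring B is traced back to a formyl group (Dakin oxidation). The aldehyde lets ring B enter as purchasable 11 and cannot act as a nucleophile during chain growth.

**18 back to 11.** The ether bonds between the C4 oxygen of rings H, F, D and B and C1 of rings I, G, E and C are cut in turn: 18 from 17 and 10, 16 from 15 and 8, 14 from 13 and 8, 12 from 11 and 8. The MOM removals 16 to 17, 14 to 15 and 12 to 13 free the next nucleophile. Cutting here makes the nucleophile always the growing chain phenol, which carries no halogen, and the electrophile a small two-ring bromide that can be used in excess. Growth is thus directional and each cycle adds two rings in two operations. The carbon attacked has only one ortho substituent.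

**8 and 10 to 2, 7 and 9.** The bond between the C2 oxygen of the catechol-type ring and the unhindered C1 of the next ring is cut. Forward, an oxidative copper coupling of a boronic acid (Chan–Lam) is used because it leaves the C–Br bond of 2 untouched, so the bifunctional blocks 8 and 10 form without protecting the bromide.

**2, 7 to 1, 3.** Phenol 2 comes from 1 by bromination ortho to the hydroxyl. Boronic acid 7 comes from 3 through MOM ether 4 and bromine–lithium exchange.

## Alternatives that were turned down

**Alternative 1:** Both ether bonds of ring H are cut, giving three fragments: the ring A–G heptamer phenol A2, the ring I–J phenol A3 and the cationic cyclopentadienylruthenium eta-6 complex A1 of 2,5-dichloro-1,3-dimethoxybenzene. Forward, the phenoxide of A2 displaces the open C5 chloride of A1 and the phenoxide of A3 then displaces the C2 chloride between the two methoxy groups, giving the ruthenium-bound decamer A4. Decomplexation and demethylation follow.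
- For: it is more convergent than the chosen route at this junction, since two ether bonds form on one ring without protecting-group steps, and substitution on a cationic arene complex runs under much milder conditions than an Ullmann coupling.
- Against: the second substitution takes place at a carbon flanked by two methoxy groups on a complex already made less electrophilic by the first aryloxy donor. The metal can migrate to one of the other nine electron-rich rings. Ruthenium is used stoichiometrically on a late intermediate.
- Comparison: A2 still contains the crowded ring A ether and five further ether bonds that must be made by ordinary couplings, so the total count of coupling steps is not lower. The chosen route gives up some convergence but removes the ring A ether from the list of aryl substitutions and uses only catalytic copper.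

**Alternative 2:** Ring C is cut at C5–C6 and traced to the squarate-derived 4-hydroxy-4-(1-aryloxyvinyl)cyclobutenone A5 carrying rings A and B. Forward, heating opens the four-membered ring to a dienylketene, which closes between the ketene carbon and the vinyl CH2 and tautomerises to the hydroquinone trimer A6.
- For: the key step is unimolecular, irreversible and regiochemically fixed by the connectivity. On predictability it is stronger than the reversible Claisen–Dieckmann sequence of the chosen route.
- Against: A6 has two free hydroxyls, on C2 and C5 of ring C. One must be methylated and the other arylated, which costs differentiation steps. The target has four rings of this kind (C, E, G, I), so either the sequence is repeated on ever larger aryl vinyl ethers or the remaining rings are joined by the same couplings the chosen route uses. Alpha-metalation of an aryl vinyl ether would compete with ortho-metalation of the polymethoxy rings.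
- Comparison: ring C is a ring that a simple phenol bromination and a copper coupling already supply, and the ring A ether remains to be made by substitution. The chosen route uses its one ring construction where coupling is weakest and needs no phenol differentiation.

**Alternative 3:** Ring F is cut at C2–C3 and C5–C6 and traced to the ring A–E 2-aryloxy-3-(dimethylamino)acrolein A7 and 1,3-dimethoxyacetone A8. Forward, both alpha carbons of A8 condense with the aldehyde and enamine carbons of A7, with loss of dimethylamine and water, to give the hexamer phenol A9 with a free hydroxyl on C4 of ring F.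
- For: it joins the chain near the middle and delivers a phenol ready for the next coupling. On convergence it is stronger than the chosen route, and it follows the same [3+3] logic.
- Against: the alpha carbons of A8 are activated by one carbonyl only, so strong base and self-condensation must be expected. Making A7 requires formylation chemistry on a pentamer whose electron-rich rings are themselves formylation substrates. Ring F is exactly the 4-oxygenated 2,6-dimethoxyphenol pattern that 3 supplies from the bottle.
- Comparison: the ring A ether and the ring G–J portion would still have to be made by couplings. The chosen route uses the doubly activated methylenes of 23 and keeps the oligomer away from electrophilic formylating agents.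

Key step: step 15

Remark: the target has no stereocenter and no hindered axis, so all structures are written without stereodescriptors; compounds 1, 3, 9, 11, 21 and 23 are taken as purchasable.

## Route

Step 1
Reactants: 1 2,3,4-trimethoxyphenol
Product: 2 6-bromo-2,3,4-trimethoxyphenol
Conditions: NBS (1.0 equiv), i-Pr2NH (10 mol%), CH2Cl2, −20 to 0 °C
Reagents that add atoms: N-bromosuccinimide, O=C1CCC(=O)N1Br
Why: Amine-mediated electrophilic bromination of a phenol delivers bromine ortho to the hydroxyl; the para position carries a methoxy group, so C6 is the only position activated by the hydroxyl.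

Step 2
Reactants: 3 4-bromo-2,6-dimethoxyphenol
Product: 4 5-bromo-1,3-dimethoxy-2-(methoxymethoxy)benzene
Conditions: MOMCl, i-Pr2NEt, CH2Cl2, 0 °C to rt
Reagents that add atoms: chloromethyl methyl ether, COCCl
Why: O-alkylation of the phenol with a reactive alpha-chloro ether; the MOM ether should survive n-BuLi, base and copper couplings and leaves under mild acid.

Step 3
Reactants: 4 5-bromo-1,3-dimethoxy-2-(methoxymethoxy)benzene
Product: 7 [3,5-dimethoxy-4-(methoxymethoxy)phenyl]boronic acid, via aryllithium 5 (not isolated), via lithium triisopropoxyarylborate 6 (not isolated)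
Conditions: n-BuLi, THF, −78 °C; B(Oi-Pr)3, −78 °C to rt; aq. NH4Cl
Reagents that add atoms: triisopropyl borate, CC(C)OB(OC(C)C)OC(C)C; water, O
Why: Bromine–lithium exchange at −78 °C is faster than ortho-lithiation beside a methoxy group; the aryllithium is trapped by the borate, and the near-neutral hydrolysis leaves the MOM ether intact.

Step 4
Reactants: 2 6-bromo-2,3,4-trimethoxyphenol; 7 [3,5-dimethoxy-4-(methoxymethoxy)phenyl]boronic acid
Product: 8 1-bromo-2-[3,5-dimethoxy-4-(methoxymethoxy)phenoxy]-3,4,5-trimethoxybenzene
Conditions: Cu(OAc)2 (0.5 equiv), pyridine, 4 Å MS, CH2Cl2, air, rt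
Reagents that add atoms: none
Why: Chan–Lam coupling: the unhindered aryl group is transferred from boron to divalent copper and the C–O bond forms by reductive elimination from trivalent copper at room temperature. Aryl bromides are not activated under these conditions, so the bromine of 2 should be kept for the later Ullmann step.

Step 5
Reactants: 2 6-bromo-2,3,4-trimethoxyphenol; 9 (3,4,5-trimethoxyphenyl)boronic acid
Product: 10 1-bromo-3,4,5-trimethoxy-2-(3,4,5-trimethoxyphenoxy)benzene
Conditions: Cu(OAc)2 (0.5 equiv), pyridine, 4 Å MS, CH2Cl2, air, rt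
Reagents that add atoms: none
Why: The same Chan–Lam coupling as in step 4 builds the ring I–J unit with its bromine untouched.

Step 6
Reactants: 11 4-hydroxy-3,5-dimethoxybenzaldehyde (syringaldehyde); 8 1-bromo-2-[3,5-dimethoxy-4-(methoxymethoxy)phenoxy]-3,4,5-trimethoxybenzene
Product: 12 ring B–D trimer aldehyde with MOM ether on C4 of ring D
Conditions: CuI (cat.), picolinic acid (cat.), K3PO4, DMSO, 110 °C, Ar
Reagents that add atoms: none
Why: Ullmann ether synthesis with picolinate-ligated copper, a system suited to 2,6-disubstituted phenoxides and ortho-substituted aryl halides. The aldehyde has no alpha hydrogen and the MOM ether is base-stable.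

Step 7
Reactants: 12 ring B–D trimer aldehyde with MOM ether on C4 of ring D
Product: 13 ring B–D trimer aldehyde with free hydroxyl on C4 of ring D
Conditions: HCl (cat.), MeOH/THF, 45 °C; then H2O
Reagents that add atoms: none
Why: Acid-catalysed acetal cleavage; methanol traps the methoxymethyl cation as dimethoxymethane before it can alkylate the electron-rich rings, and any dimethyl acetal of the aldehyde reverts on aqueous work-up.

Step 8
Reactants: 13 ring B–D trimer aldehyde with free hydroxyl on C4 of ring D; 8 1-bromo-2-[3,5-dimethoxy-4-(methoxymethoxy)phenoxy]-3,4,5-trimethoxybenzene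
Product: 14 ring B–F pentamer aldehyde with MOM ether on C4 of ring F
Conditions: CuI (cat.), picolinic acid (cat.), K3PO4, DMSO, 110 °C, Ar
Reagents that add atoms: none
Why: Ullmann ether synthesis as in step 6; the phenoxide is now a 4-aryloxy-2,6-dimethoxyphenoxide, which is more electron-rich than that of 11 and should couple more readily.

Step 9
Reactants: 14 ring B–F pentamer aldehyde with MOM ether on C4 of ring F
Product: 15 ring B–F pentamer aldehyde with free hydroxyl on C4 of ring F
Conditions: HCl (cat.), MeOH/THF, 45 °C; then H2O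
Reagents that add atoms: none
Why: Acid-catalysed MOM cleavage as in step 7; diaryl and methyl ethers are inert to dilute acid.

Step 10
Reactants: 15 ring B–F pentamer aldehyde with free hydroxyl on C4 of ring F; 8 1-bromo-2-[3,5-dimethoxy-4-(methoxymethoxy)phenoxy]-3,4,5-trimethoxybenzene
Product: 16 ring B–H heptamer aldehyde with MOM ether on C4 of ring H
Conditions: CuI (cat.), picolinic acid (cat.), K3PO4, DMSO, 110 °C, Ar
Reagents that add atoms: none
Why: Ullmann ether synthesis as in step 8, with the small bromide 8 used in excess to drive conversion of the larger phenol.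

Step 11
Reactants: 16 ring B–H heptamer aldehyde with MOM ether on C4 of ring H
Product: 17 ring B–H heptamer aldehyde with free hydroxyl on C4 of ring H
Conditions: HCl (cat.), MeOH/THF, 45 °C; then H2O
Reagents that add atoms: none
Why: Acid-catalysed MOM cleavage as in step 7.

Step 12
Reactants: 17 ring B–H heptamer aldehyde with free hydroxyl on C4 of ring H; 10 1-bromo-3,4,5-trimethoxy-2-(3,4,5-trimethoxyphenoxy)benzene
Product: 18 ring B–J nonamer aldehyde (formyl on C1 of ring B; 23 methyl ethers)
Conditions: CuI (cat.), picolinic acid (cat.), K3PO4, DMSO, 110 °C, Ar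
Reagents that add atoms: none
Why: Ullmann ether synthesis as in step 8; the bromide 10 brings rings I and J together and completes the chain.

Step 13
Reactants: 18 ring B–J nonamer aldehyde
Product: 20 ring B–J nonamer phenol (free hydroxyl on C1 of ring B; 23 methyl ethers), via nonamer aryl formate 19 (not isolated)
Conditions: mCPBA, CH2Cl2, 0 °C to rt; then HCl (cat.), MeOH, rt
Reagents that add atoms: 3-chloroperoxybenzoic acid, OOC(=O)c1cccc(Cl)c1
Why: Dakin-type Baeyer–Villiger oxidation: the electron-rich 4-aryloxy-3,5-dimethoxyphenyl group migrates in the Criegee intermediate to give the aryl formate, which is methanolysed to the phenol.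

Step 14
Reactants: 20 ring B–J nonamer phenol; 21 dimethyl 2-chloromalonate
Product: 22 dimethyl 2-aryloxymalonate of the ring B–J nonamer
Conditions: K2CO3, acetone, reflux
Reagents that add atoms: none
Why: SN2 displacement of chloride from the malonate carbon by an unhindered phenoxide, the standard way to aryloxymalonates; the ether that will be the crowded ring A ether is formed here at an sp3 carbon.

Step 15
Reactants: 22 dimethyl 2-aryloxymalonate of the ring B–J nonamer; 23 dimethyl 3-oxopentanedioate
Product: 25 decamer with ring A as dimethyl 5-aryloxy-2,4,6-trihydroxyisophthalate, via open-chain Claisen adduct 24 (not isolated)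
Conditions: Mg(OMe)2 (3 equiv), 23 (2 equiv), MeOH/toluene, reflux with removal of MeOH (to ca. 105 °C), Ar; then 1 M HCl
Reagents that add atoms: none
Why: Mg(OMe)2 converts 23 into its chelated magnesium enolate, one methylene carbon of which adds to an ester carbonyl of 22 and expels methoxide (Claisen acylation) to give the open tetracarbonyl chain 24 as a chelate. The second methylene of the former oxoglutarate then attacks the remaining ester of the malonate unit in a Dieckmann closure (6-exo-trig at the ester carbonyl, enolate carbon inside the new ring), and loss of methoxide gives a 2-aryloxycyclohexane-1,3,5-trione that enolises to the aromatic triol 25. The closest known reaction type is the classical alkoxide condensation of malonic esters with 3-oxoglutaric esters to phloroglucinol dicarboxylates. All steps before aromatisation are reversible, and the aromatic, chelated phenoxide is the thermodynamic sink that pulls the equilibria forward as methanol is distilled off. No stereocenter is formed. The step needs attack through carbon and not through enolate oxygen, which would lead to pyranones; the doubly activated methylenes, the magnesium chelate that ties up the enolate oxygens, and the reversibility of O-acylation under methoxide should secure this. It also needs cross-condensation to beat self-condensation of 23, which is addressed by enolising 23 fully before heating, so that its ketone is no longer an electrophile, and by using it in excess over 22. Because the ring A ether enters as the sp3 C–O bond of 22, no hindered aryl carbon is attacked.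

Step 16
Reactants: 25 decamer with ring A as dimethyl 5-aryloxy-2,4,6-trihydroxyisophthalate
Product: 27 decamer with ring A as free 2,4,6-trihydroxyphenyl ether (rings B–J as 23 methyl ethers), via isophthalic diacid 26 (not isolated)
Conditions: KOH, H2O/1,4-dioxane (degassed), 90 °C, Ar; then 2 M HCl, 60 °C
Reagents that add atoms: none
Why: Ester saponification followed by decarboxylation; carboxyl groups flanked by two hydroxyls on a trihydroxybenzene lose CO2 readily after ipso protonation, and methyl and diaryl ethers are stable to hot alkali.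

Step 17
Reactants: 27 decamer with ring A as free 2,4,6-trihydroxyphenyl ether
Product: 28 target decamer CNP0255890.0 (26 free hydroxyls)
Conditions: BBr3 (large excess), CH2Cl2, −78 °C to rt; then MeOH, H2O; Ar throughout
Reagents that add atoms: none
Why: Lewis acid cleavage of aryl methyl ethers: bromide attacks the methyl carbon of each boron-bound ether. The diaryl ether bonds offer no carbon open to SN2 attack and should remain.

## Compound list

1 | 2,3,4-trimethoxyphenol | COc1ccc(O)c(OC)c1OC | starting material
2 | 6-bromo-2,3,4-trimethoxyphenol | COc1cc(Br)c(O)c(OC)c1OC | intermediate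
3 | 4-bromo-2,6-dimethoxyphenol | COc1cc(Br)cc(OC)c1O | starting material
4 | 5-bromo-1,3-dimethoxy-2-(methoxymethoxy)benzene | COCOc1c(OC)cc(Br)cc1OC | intermediate
5 | [3,5-dimethoxy-4-(methoxymethoxy)phenyl]lithium | [Li]c1cc(OC)c(OCOC)c(OC)c1 | intermediate
6 | lithium triisopropoxy[3,5-dimethoxy-4-(methoxymethoxy)phenyl]borate | [Li+].CC(C)O[B-](OC(C)C)(OC(C)C)c1cc(OC)c(OCOC)c(OC)c1 | intermediate
7 | [3,5-dimethoxy-4-(methoxymethoxy)phenyl]boronic acid | COCOc1c(OC)cc(B(O)O)cc1OC | intermediate
8 | 1-bromo-2-[3,5-dimethoxy-4-(methoxymethoxy)phenoxy]-3,4,5-trimethoxybenzene | Brc1cc(OC)c(OC)c(OC)c1Oc1cc(OC)c(OCOC)c(OC)c1 | intermediate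
9 | (3,4,5-trimethoxyphenyl)boronic acid | COc1cc(B(O)O)cc(OC)c1OC | starting material
10 | 1-bromo-3,4,5-trimethoxy-2-(3,4,5-trimethoxyphenoxy)benzene | Brc1cc(OC)c(OC)c(OC)c1Oc1cc(OC)c(OC)c(OC)c1 | intermediate
11 | 4-hydroxy-3,5-dimethoxybenzaldehyde (syringaldehyde) | COc1cc(C=O)cc(OC)c1O | starting material
12 | ring B–D trimer aldehyde, MOM ether on C4 of ring D: 3,5-dimethoxy-4-{2-[3,5-dimethoxy-4-(methoxymethoxy)phenoxy]-3,4,5-trimethoxyphenoxy}benzaldehyde | O=Cc1cc(OC)c(c(OC)c1)Oc1cc(OC)c(OC)c(OC)c1Oc1cc(OC)c(OCOC)c(OC)c1 | intermediate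
13 | ring B–D trimer aldehyde, free hydroxyl on C4 of ring D | O=Cc1cc(OC)c(c(OC)c1)Oc1cc(OC)c(OC)c(OC)c1Oc1cc(OC)c(O)c(OC)c1 | intermediate
14 | ring B–F pentamer aldehyde, MOM ether on C4 of ring F | O=Cc1cc(OC)c(c(OC)c1)Oc1cc(OC)c(OC)c(OC)c1Oc1cc(OC)c(c(OC)c1)Oc1cc(OC)c(OC)c(OC)c1Oc1cc(OC)c(OCOC)c(OC)c1 | intermediate
15 | ring B–F pentamer aldehyde, free hydroxyl on C4 of ring F | O=Cc1cc(OC)c(c(OC)c1)Oc1cc(OC)c(OC)c(OC)c1Oc1cc(OC)c(c(OC)c1)Oc1cc(OC)c(OC)c(OC)c1Oc1cc(OC)c(O)c(OC)c1 | intermediate
16 | ring B–H heptamer aldehyde, MOM ether on C4 of ring H | O=Cc1cc(OC)c(c(OC)c1)Oc1cc(OC)c(OC)c(OC)c1Oc1cc(OC)c(c(OC)c1)Oc1cc(OC)c(OC)c(OC)c1Oc1cc(OC)c(c(OC)c1)Oc1cc(OC)c(OC)c(OC)c1Oc1cc(OC)c(OCOC)c(OC)c1 | intermediate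
17 | ring B–H heptamer aldehyde, free hydroxyl on C4 of ring H | O=Cc1cc(OC)c(c(OC)c1)Oc1cc(OC)c(OC)c(OC)c1Oc1cc(OC)c(c(OC)c1)Oc1cc(OC)c(OC)c(OC)c1Oc1cc(OC)c(c(OC)c1)Oc1cc(OC)c(OC)c(OC)c1Oc1cc(OC)c(O)c(OC)c1 | intermediate
18 | ring B–J nonamer aldehyde (formyl on C1 of ring B, 23 methyl ethers) | O=Cc1cc(OC)c(c(OC)c1)Oc1cc(OC)c(OC)c(OC)c1Oc1cc(OC)c(c(OC)c1)Oc1cc(OC)c(OC)c(OC)c1Oc1cc(OC)c(c(OC)c1)Oc1cc(OC)c(OC)c(OC)c1Oc1cc(OC)c(c(OC)c1)Oc1cc(OC)c(OC)c(OC)c1Oc1cc(OC)c(OC)c(OC)c1 | intermediate
19 | ring B–J nonamer aryl formate (formyloxy on C1 of ring B) | O=COc1cc(OC)c(c(OC)c1)Oc1cc(OC)c(OC)c(OC)c1Oc1cc(OC)c(c(OC)c1)Oc1cc(OC)c(OC)c(OC)c1Oc1cc(OC)c(c(OC)c1)Oc1cc(OC)c(OC)c(OC)c1Oc1cc(OC)c(c(OC)c1)Oc1cc(OC)c(OC)c(OC)c1Oc1cc(OC)c(OC)c(OC)c1 | intermediate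
20 | ring B–J nonamer phenol (free hydroxyl on C1 of ring B, 23 methyl ethers) | Oc1cc(OC)c(c(OC)c1)Oc1cc(OC)c(OC)c(OC)c1Oc1cc(OC)c(c(OC)c1)Oc1cc(OC)c(OC)c(OC)c1Oc1cc(OC)c(c(OC)c1)Oc1cc(OC)c(OC)c(OC)c1Oc1cc(OC)c(c(OC)c1)Oc1cc(OC)c(OC)c(OC)c1Oc1cc(OC)c(OC)c(OC)c1 | intermediate
21 | dimethyl 2-chloromalonate | COC(=O)C(Cl)C(=O)OC | starting material
22 | dimethyl 2-aryloxymalonate of the ring B–J nonamer | COC(=O)C(Oc1cc(OC)c(c(OC)c1)Oc1cc(OC)c(OC)c(OC)c1Oc1cc(OC)c(c(OC)c1)Oc1cc(OC)c(OC)c(OC)c1Oc1cc(OC)c(c(OC)c1)Oc1cc(OC)c(OC)c(OC)c1Oc1cc(OC)c(c(OC)c1)Oc1cc(OC)c(OC)c(OC)c1Oc1cc(OC)c(OC)c(OC)c1)C(=O)OC | intermediate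
23 | dimethyl 3-oxopentanedioate | COC(=O)CC(=O)CC(=O)OC | starting material
24 | open-chain Claisen adduct: trimethyl 1-aryloxy-2,4-dioxopentane-1,3,5-tricarboxylate of the nonamer | COC(=O)C(Oc1cc(OC)c(c(OC)c1)Oc1cc(OC)c(OC)c(OC)c1Oc1cc(OC)c(c(OC)c1)Oc1cc(OC)c(OC)c(OC)c1Oc1cc(OC)c(c(OC)c1)Oc1cc(OC)c(OC)c(OC)c1Oc1cc(OC)c(c(OC)c1)Oc1cc(OC)c(OC)c(OC)c1Oc1cc(OC)c(OC)c(OC)c1)C(=O)C(C(=O)OC)C(=O)CC(=O)OC | intermediate
25 | decamer with ring A as dimethyl 5-aryloxy-2,4,6-trihydroxyisophthalate | COC(=O)c2c(O)c(Oc1cc(OC)c(c(OC)c1)Oc1cc(OC)c(OC)c(OC)c1Oc1cc(OC)c(c(OC)c1)Oc1cc(OC)c(OC)c(OC)c1Oc1cc(OC)c(c(OC)c1)Oc1cc(OC)c(OC)c(OC)c1Oc1cc(OC)c(c(OC)c1)Oc1cc(OC)c(OC)c(OC)c1Oc1cc(OC)c(OC)c(OC)c1)c(O)c(C(=O)OC)c2O | intermediate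
26 | decamer with ring A as 5-aryloxy-2,4,6-trihydroxyisophthalic acid | OC(=O)c2c(O)c(Oc1cc(OC)c(c(OC)c1)Oc1cc(OC)c(OC)c(OC)c1Oc1cc(OC)c(c(OC)c1)Oc1cc(OC)c(OC)c(OC)c1Oc1cc(OC)c(c(OC)c1)Oc1cc(OC)c(OC)c(OC)c1Oc1cc(OC)c(c(OC)c1)Oc1cc(OC)c(OC)c(OC)c1Oc1cc(OC)c(OC)c(OC)c1)c(O)c(C(=O)O)c2O | intermediate
27 | decamer with ring A as free 2,4,6-trihydroxyphenyl ether, rings B–J as 23 methyl ethers | Oc2cc(O)c(Oc1cc(OC)c(c(OC)c1)Oc1cc(OC)c(OC)c(OC)c1Oc1cc(OC)c(c(OC)c1)Oc1cc(OC)c(OC)c(OC)c1Oc1cc(OC)c(c(OC)c1)Oc1cc(OC)c(OC)c(OC)c1Oc1cc(OC)c(c(OC)c1)Oc1cc(OC)c(OC)c(OC)c1Oc1cc(OC)c(OC)c(OC)c1)c(O)c2 | intermediate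
28 | target decamer CNP0255890.0 | Oc1cc(O)c(Oc2cc(O)c(Oc3cc(O)c(O)c(O)c3Oc3cc(O)c(Oc4cc(O)c(O)c(O)c4Oc4cc(O)c(Oc5cc(O)c(O)c(O)c5Oc5cc(O)c(Oc6cc(O)c(O)c(O)c6Oc6cc(O)c(O)c(O)c6)c(O)c5)c(O)c4)c(O)c3)c(O)c2)c(O)c1 | target

## Step count and risk

Total step count: 17. Longest linear sequence: 15 steps (steps 2, 3, 4 and 6 to 17, from 3 to 28).

**Step 15 (key step).** The acidic methine of 22 may be deprotonated under the reaction conditions, which switches off the electrophilicity of both its esters. The first Claisen acylation could then stall while 23 condenses with itself, or the open chain could lactonise through enolate oxygen instead of closing through carbon. Fallback, separating acylation from ring closure: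
- 22 is half-saponified with one equivalent of KOH in MeOH at 0 °C to the malonic half ester F4.
- F4 is converted with oxalyl chloride and catalytic DMF into the acid chloride F5.
- F5 acylates the magnesium enolate of 23 at carbon (MgCl2, Et3N, MeCN, 0 °C) to give 24, which is isolated.
- 24 is then closed by Dieckmann condensation with NaOMe in MeOH, returning to the route at 25.

**Step 6.** The phenoxide of 11 is both hindered and deactivated by the para formyl group, so C–O bond formation at copper may be slower than hydrodebromination of 8. The later Ullmann steps 8, 10 and 12 use more electron-rich phenoxides and should be easier, though on larger substrates. Fallback with reversed polarity: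
- 8 is hydroxylated (Pd2(dba)3, 2-di-tert-butylphosphino-2′,4′,6′-triisopropylbiphenyl, KOH, dioxane/H2O, 100 °C) to 2-[3,5-dimethoxy-4-(methoxymethoxy)phenoxy]-3,4,5-trimethoxyphenol F3.
- F3, a phenol with only one ortho substituent, is coupled with purchasable 4-bromo-3,5-dimethoxybenzaldehyde, an aldehyde-activated bromide, under Pd(OAc)2 and the same phosphine with K3PO4 in toluene at 100 °C.
- This returns to the route at 12.

**Step 1.** Bromination may occur in part at C5, para to the C2 methoxy group, or the para-methoxyphenol may be oxidised towards a quinone. Fallback by directed metalation: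
- 1 is converted with MOMCl and i-Pr2NEt into 1,2,3-trimethoxy-4-(methoxymethoxy)benzene F1.
- F1 is lithiated ortho to the MOM ether, the stronger directing group (n-BuLi, THF, 0 °C), and quenched with 1,2-dibromotetrachloroethane to 1-bromo-3,4,5-trimethoxy-2-(methoxymethoxy)benzene F2.
- F2 is cleaved with HCl in MeOH, returning to the route at 2.

**Step 17.** Cleavage of 23 methyl ethers in one operation may stay incomplete at a few positions, and the free polyphenol may degrade oxidatively during isolation. Fallback by isolation as a stable derivative: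
- 27 is treated with BBr3, or with AlCl3/EtSH if boron chelation by the trihydroxy rings stalls the cleavage.
- The crude product is not isolated as the free phenol but acetylated (Ac2O, pyridine) to the 26-fold acetate F6.
- F6 is stable in air and can be separated by chromatography from incompletely demethylated material.
- Acid-catalysed methanolysis of F6 (HCl in degassed MeOH) returns to the route at 28.

## Further compounds

F1 | step 1 | 1,2,3-trimethoxy-4-(methoxymethoxy)benzene | COCOc1ccc(OC)c(OC)c1OC
F2 | step 1 | 1-bromo-3,4,5-trimethoxy-2-(methoxymethoxy)benzene | COCOc1c(Br)cc(OC)c(OC)c1OC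
F3 | step 6 | 2-[3,5-dimethoxy-4-(methoxymethoxy)phenoxy]-3,4,5-trimethoxyphenol | Oc1cc(OC)c(OC)c(OC)c1Oc1cc(OC)c(OCOC)c(OC)c1
F4 | step 15 | 2-aryloxy-3-methoxy-3-oxopropanoic acid of the ring B–J nonamer (malonic half ester) | COC(=O)C(Oc1cc(OC)c(c(OC)c1)Oc1cc(OC)c(OC)c(OC)c1Oc1cc(OC)c(c(OC)c1)Oc1cc(OC)c(OC)c(OC)c1Oc1cc(OC)c(c(OC)c1)Oc1cc(OC)c(OC)c(OC)c1Oc1cc(OC)c(c(OC)c1)Oc1cc(OC)c(OC)c(OC)c1Oc1cc(OC)c(OC)c(OC)c1)C(O)=O
F5 | step 15 | methyl 2-aryloxy-3-chloro-3-oxopropanoate of the ring B–J nonamer (acid chloride) | COC(=O)C(Oc1cc(OC)c(c(OC)c1)Oc1cc(OC)c(OC)c(OC)c1Oc1cc(OC)c(c(OC)c1)Oc1cc(OC)c(OC)c(OC)c1Oc1cc(OC)c(c(OC)c1)Oc1cc(OC)c(OC)c(OC)c1Oc1cc(OC)c(c(OC)c1)Oc1cc(OC)c(OC)c(OC)c1Oc1cc(OC)c(OC)c(OC)c1)C(Cl)=O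
F6 | step 17 | 26-fold acetate of the target decamer | CC(=O)Oc1cc(OC(C)=O)c(Oc2cc(OC(C)=O)c(Oc3cc(OC(C)=O)c(OC(C)=O)c(OC(C)=O)c3Oc3cc(OC(C)=O)c(Oc4cc(OC(C)=O)c(OC(C)=O)c(OC(C)=O)c4Oc4cc(OC(C)=O)c(Oc5cc(OC(C)=O)c(OC(C)=O)c(OC(C)=O)c5Oc5cc(OC(C)=O)c(Oc6cc(OC(C)=O)c(OC(C)=O)c(OC(C)=O)c6Oc6cc(OC(C)=O)c(OC(C)=O)c(OC(C)=O)c6)c(OC(C)=O)c5)c(OC(C)=O)c4)c(OC(C)=O)c3)c(OC(C)=O)c2)c(OC(C)=O)c1
A1 | alternative 1 | cyclopentadienylruthenium eta-6 complex of 2,5-dichloro-1,3-dimethoxybenzene, hexafluorophosphate (written as separated ions) | COc1cc(Cl)cc(OC)c1Cl.[Ru+2].c1cc[cH-]c1.F[P-](F)(F)(F)(F)F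
A2 | alternative 1 | permethylated ring A–G heptamer phenol, free hydroxyl on C2 of ring G | COc1cc(OC)c(c(OC)c1)Oc1cc(OC)c(c(OC)c1)Oc1cc(OC)c(OC)c(OC)c1Oc1cc(OC)c(c(OC)c1)Oc1cc(OC)c(OC)c(OC)c1Oc1cc(OC)c(c(OC)c1)Oc1cc(OC)c(OC)c(OC)c1O
A3 | alternative 1 | ring I–J phenol: 3,4,5-trimethoxy-2-(3,4,5-trimethoxyphenoxy)phenol | Oc1cc(OC)c(OC)c(OC)c1Oc1cc(OC)c(OC)c(OC)c1
A4 | alternative 1 | permethylated decamer bound eta-6 through ring H to cyclopentadienylruthenium, hexafluorophosphate (written as separated ions) | COc1cc(OC)c(c(OC)c1)Oc1cc(OC)c(c(OC)c1)Oc1cc(OC)c(OC)c(OC)c1Oc1cc(OC)c(c(OC)c1)Oc1cc(OC)c(OC)c(OC)c1Oc1cc(OC)c(c(OC)c1)Oc1cc(OC)c(OC)c(OC)c1Oc1cc(OC)c(c(OC)c1)Oc1cc(OC)c(OC)c(OC)c1Oc1cc(OC)c(OC)c(OC)c1.[Ru+2].c1cc[cH-]c1.F[P-](F)(F)(F)(F)F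
A5 | alternative 2 | 4-hydroxy-2,3-dimethoxy-4-(1-aryloxyvinyl)cyclobut-2-en-1-one carrying rings A and B | COc1cc(OC)c(c(OC)c1)Oc1cc(OC)c(c(OC)c1)OC(=C)C1(O)C(OC)=C(OC)C1=O
A6 | alternative 2 | ring A–C trimer with free hydroxyls on C2 and C5 of ring C | COc1cc(OC)c(c(OC)c1)Oc1cc(OC)c(c(OC)c1)Oc1cc(O)c(OC)c(OC)c1O
A7 | alternative 3 | ring A–E 2-aryloxy-3-(dimethylamino)acrolein | COc1cc(OC)c(c(OC)c1)Oc1cc(OC)c(c(OC)c1)Oc1cc(OC)c(OC)c(OC)c1Oc1cc(OC)c(c(OC)c1)Oc1cc(OC)c(OC)c(OC)c1OC(C=O)=CN(C)C
A8 | alternative 3 | 1,3-dimethoxyacetone | COCC(=O)COC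
A9 | alternative 3 | ring A–F hexamer phenol with free hydroxyl on C4 of ring F | COc1cc(OC)c(c(OC)c1)Oc1cc(OC)c(c(OC)c1)Oc1cc(OC)c(OC)c(OC)c1Oc1cc(OC)c(c(OC)c1)Oc1cc(OC)c(OC)c(OC)c1Oc1cc(OC)c(O)c(OC)c1
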